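The route rests on cutting ring C at O1–C8a, the aryl–oxygen bond. It exploits the fact that O1 ties the C2 stereocentre to C8a, the ring A carbon lying between prenyl-bearing C8 and acyl-bearing C4a. The chelated phenol at that site of a 3-prenylphloroacetophenone is turned into a triflate leaving group, which locks the 8-prenyl pattern. One palladium-catalysed intramolecular etherification then closes ring C without breaking any bond at C2, whose S configuration stems from a boron aldol reaction. The cyclisation substrate is an open-chain, tris-MOM-protected anti-1,3-diaryl-1,3-propanediol bearing the C8a triflate. C4 is parked at the alcohol level so that retro-aldol and chalcone-forming pathways are closed.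

Key step: step 9

Assumption: the S sense of the aldol reaction in step 7 is assigned to (+)-Ipc2BCl by analogy with its reactions of methyl ketones with unsaturated aldehydes. It is to be checked by Mosher ester analysis of the aldol product, and the equally available antipodal reagent would be used if the sense proved opposite.

Step 1
Reactants: 1 2,4,6-trihydroxyacetophenone; 2 1-bromo-3-methylbut-2-ene (prenyl bromide)
Product: 3 1-[2,4,6-trihydroxy-3-(3-methylbut-2-enyl)phenyl]ethanone
Conditions: DBU (1 equiv), 2 (1 equiv), THF, 0 °C → rt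
Reagents that add atoms: none
Why: Nuclear C-alkylation of an acylphloroglucinol phenoxide by a soft primary allylic bromide (SN2) is a known reaction of this substrate class, C3 and C5 are equivalent so no regiochemical question arises, and one equivalent of bromide limits double prenylation.

Step 2
Reactants: 3 1-[2,4,6-trihydroxy-3-(3-methylbut-2-enyl)phenyl]ethanone
Product: 4 1-[2-hydroxy-4,6-bis(methoxymethoxy)-3-(3-methylbut-2-enyl)phenyl]ethanone
Conditions: MOMCl (2.2 equiv), iPr2NEt, CH2Cl2, 0 °C → rt
Reagents that add atoms: chloromethyl methyl ether (MOMCl), COCCl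
Why: Williamson-type O-alkylation should take the unchelated 4-OH and the less hindered 6-OH, whereas the 2-OH, squeezed between acetyl and prenyl groups and hydrogen-bonded to the carbonyl oxygen, should stay free, in line with the selective dialkylation behaviour of 3-prenylphloroacetophenone.

Step 3
Reactants: 4 1-[2-hydroxy-4,6-bis(methoxymethoxy)-3-(3-methylbut-2-enyl)phenyl]ethanone
Product: 5 2-acetyl-3,5-bis(methoxymethoxy)-6-(3-methylbut-2-enyl)phenyl trifluoromethanesulfonate
Conditions: Tf2O, pyridine, CH2Cl2, −20 → 0 °C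
Reagents that add atoms: trifluoromethanesulfonic anhydride, O=S(=O)(OS(=O)(=O)C(F)(F)F)C(F)(F)F
Why: O-sulfonylation of a chelated 2-acylphenol with the small and highly electrophilic anhydride is standard, and the cold pyridine-buffered medium should leave the MOM ethers, the alkene and the methyl ketone untouched.

Step 4
Reactants: 6 7-hydroxy-2,2-dimethylchroman-4-one
Product: 8 2,2-dimethyl-2H-chromen-7-ol, via 2,2-dimethylchromane-4,7-diol 7 (not isolated)
Conditions: NaBH4, MeOH, 0 °C → rt; then 2 M aq. HCl, THF, rt
Reagents that add atoms: none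
Why: Borohydride reduction gives a benzylic alcohol that is para to the phenol and ortho to the ring oxygen, so mild acid should dehydrate it (E1 through a stabilised benzylic cation) to the conjugated chromene, which is the classical chromanone-to-chromene sequence.

Step 5
Reactants: 8 2,2-dimethyl-2H-chromen-7-ol
Product: 9 7-hydroxy-2,2-dimethyl-2H-chromene-6-carbaldehyde
Conditions: MgCl2, Et3N, (CH2O)n, MeCN, reflux; cold 1 M HCl work-up
Reagents that add atoms: paraformaldehyde (source of formaldehyde), C=O
Why: In the Casnati–Skattebøl ortho-formylation the magnesium phenoxide delivers formaldehyde to an ortho carbon and a second formaldehyde oxidises the benzylic alkoxide by hydride transfer, C6 (para to the ring oxygen, one neighbour) should be preferred over C8 (wedged between two oxygens), and the basic medium suits the acid-sensitive chromene.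

Step 6
Reactants: 9 7-hydroxy-2,2-dimethyl-2H-chromene-6-carbaldehyde
Product: 10 7-(methoxymethoxy)-2,2-dimethyl-2H-chromene-6-carbaldehyde
Conditions: MOMCl, iPr2NEt, CH2Cl2, 0 °C → reflux
Reagents that add atoms: chloromethyl methyl ether (MOMCl), COCCl
Why: O-alkylation of the single, salicylaldehyde-type phenol with MOMCl and a hindered amine base is routine and removes the acidic proton that would quench the boron enolate of the next step.

Step 7
Reactants: 5 2-acetyl-3,5-bis(methoxymethoxy)-6-(3-methylbut-2-enyl)phenyl trifluoromethanesulfonate; 10 7-(methoxymethoxy)-2,2-dimethyl-2H-chromene-6-carbaldehyde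
Product: 13 2-{(3S)-3-hydroxy-3-[7-(methoxymethoxy)-2,2-dimethyl-2H-chromen-6-yl]propanoyl}-3,5-bis(methoxymethoxy)-6-(3-methylbut-2-enyl)phenyl trifluoromethanesulfonate, via enol diisopinocampheylborinate 11 (not isolated), via boron aldolate 12 (not isolated)
Conditions: (+)-Ipc2BCl, Et3N, Et2O, 0 °C; 10, −78 → −20 °C; then 30% H2O2, MeOH, pH 7 buffer, 0 °C
Reagents that add atoms: none
Why: Ipc2BCl and Et3N enolise the only enolisable position of methyl ketone 5, the enol borinate adds to aldehyde 10 through a cyclic boron-bound transition state in which the isopinocampheyl ligands derived from (−)-α-pinene distinguish the aldehyde faces and should set the carbinol carbon (flavanone C2) as S (reagent-controlled boron aldol reaction, Paterson aldol), and the neutral peroxide work-up spares triflate, MOM ethers and both alkenes.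

Step 8
Reactants: 13 2-{(3S)-3-hydroxy-3-[7-(methoxymethoxy)-2,2-dimethyl-2H-chromen-6-yl]propanoyl}-3,5-bis(methoxymethoxy)-6-(3-methylbut-2-enyl)phenyl trifluoromethanesulfonate
Product: 14 2-{(1S,3S)-1,3-dihydroxy-3-[7-(methoxymethoxy)-2,2-dimethyl-2H-chromen-6-yl]propyl}-3,5-bis(methoxymethoxy)-6-(3-methylbut-2-enyl)phenyl trifluoromethanesulfonate
Conditions: Me4NBH(OAc)3, MeCN–AcOH (1:1), −30 → −20 °C; aq. NaHCO3 and potassium sodium tartrate work-up
Reagents that add atoms: none
Why: In the Evans–Saksena reduction the existing hydroxyl exchanges an acetate on boron and hydride is delivered intramolecularly through a chair-like six-membered transition state, which should place the new hydroxyl anti and set the ring A carbinol (flavanone C4) as S, while the reagent is too weak to reduce the hindered ketone externally and the cold acetic acid medium tolerates the MOM ethers.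

Step 9
Reactants: 14 2-{(1S,3S)-1,3-dihydroxy-3-[7-(methoxymethoxy)-2,2-dimethyl-2H-chromen-6-yl]propyl}-3,5-bis(methoxymethoxy)-6-(3-methylbut-2-enyl)phenyl trifluoromethanesulfonate
Product: 15 (2S,4S)-5,7-bis(methoxymethoxy)-2-[7-(methoxymethoxy)-2,2-dimethyl-2H-chromen-6-yl]-8-(3-methylbut-2-enyl)chroman-4-ol
Conditions: Pd(OAc)2 (5 mol %), 2-(di-tert-butylphosphino)-1,1′-binaphthyl (6 mol %), K3PO4 (anhydrous, finely ground), 4 Å MS, toluene, 80 °C
Reagents that add atoms: none
Why: The cycle opens with oxidative addition of zerovalent palladium, formed in situ, to the C8a–OTf bond (C8a is meta to both ring A MOM ethers and so is not deactivated by resonance); the C2 hydroxyl then binds to the cationic divalent palladium centre, is deprotonated there by K3PO4, and C–O reductive elimination forges O1–C8a. The closest known reaction type is the Buchwald–Hartwig intramolecular etherification of aryl halides with secondary alcohols to chromans, in which enantioenriched carbinols keep their configuration, and aryl triflates are established C–O coupling partners with the same ligand family and K3PO4 in toluene. Ring C closes in the six-membered mode by contraction of a seven-membered palladacycle (Pd, C8a, C4a, C4, C3, C2, O1). No stereocentre is created and no bond at C2 or C4 is broken, so (1S,3S) in 14 becomes (2S,4S) in 15, the 2,4-cis chromanol with aryl and hydroxyl groups both pseudo-equatorial, which makes the anti diol the better diastereomer to cyclise. The choice between the two hydroxyls is secured by ring size, because the C4 alkoxide could only give a benzoxete and its five-membered chelate holds the carbinol hydrogen away from the metal, so it is a reversible dead end. Reductive elimination should outrun beta-hydride elimination thanks to the bulky electron-rich phosphine and the two ortho substituents at C8 and C4a, and the insoluble weak base in dry toluene keeps free alkoxide low so that S–O cleavage of the triflate is held back.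

Step 10
Reactants: 15 (2S,4S)-5,7-bis(methoxymethoxy)-2-[7-(methoxymethoxy)-2,2-dimethyl-2H-chromen-6-yl]-8-(3-methylbut-2-enyl)chroman-4-ol
Product: 16 (2S)-5,7-bis(methoxymethoxy)-2-[7-(methoxymethoxy)-2,2-dimethyl-2H-chromen-6-yl]-8-(3-methylbut-2-enyl)chroman-4-one
Conditions: Dess–Martin periodinane, NaHCO3, CH2Cl2, 0 °C → rt
Reagents that add atoms: none
Why: The Dess–Martin oxidation converts the single free secondary alcohol into the ketone under buffered, nearly neutral conditions that should neither ionise the electron-rich benzylic position, nor attack the two alkenes, nor open ring C by beta-elimination, so C2 stays S.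

Step 11
Reactants: 16 (2S)-5,7-bis(methoxymethoxy)-2-[7-(methoxymethoxy)-2,2-dimethyl-2H-chromen-6-yl]-8-(3-methylbut-2-enyl)chroman-4-one
Product: 17 (2S)-5,7-dihydroxy-2-(7-hydroxy-2,2-dimethyl-2H-chromen-6-yl)-8-(3-methylbut-2-enyl)chroman-4-one (CNP0150213.1)
Conditions: HCl (1 M in MeOH), MeOH–THF, rt (→ 40 °C if needed), stopped at full conversion
Reagents that add atoms: none
Why: Acid-catalysed acetal exchange with methanol should strip the three aryl MOM ethers (the 5-O-MOM group first, since the freed phenol chelates the C4 carbonyl) under conditions well below those needed for cyclisation of the prenyl group onto the 7-OH, attack on the chromene or opening of ring C, a deprotection that is routine for MOM-protected prenylated chalcones and flavanones and involves no bond at C2.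

Compound list
1 | 2,4,6-trihydroxyacetophenone | CC(=O)c1c(O)cc(O)cc1O | starting material
2 | 1-bromo-3-methylbut-2-ene | CC(C)=CCBr | starting material
3 | 1-[2,4,6-trihydroxy-3-(3-methylbut-2-enyl)phenyl]ethanone | CC(=O)c1c(O)cc(O)c(CC=C(C)C)c1O | intermediate
4 | 1-[2-hydroxy-4,6-bis(methoxymethoxy)-3-(3-methylbut-2-enyl)phenyl]ethanone | CC(=O)c1c(OCOC)cc(OCOC)c(CC=C(C)C)c1O | intermediate
5 | 2-acetyl-3,5-bis(methoxymethoxy)-6-(3-methylbut-2-enyl)phenyl trifluoromethanesulfonate | CC(=O)c1c(OCOC)cc(OCOC)c(CC=C(C)C)c1OS(=O)(=O)C(F)(F)F | intermediate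
6 | 7-hydroxy-2,2-dimethylchroman-4-one | CC1(C)CC(=O)c2ccc(O)cc2O1 | starting material
7 | 2,2-dimethylchromane-4,7-diol (racemic, not isolated) | CC1(C)CC(O)c2ccc(O)cc2O1 | intermediate
8 | 2,2-dimethyl-2H-chromen-7-ol | CC1(C)C=Cc2ccc(O)cc2O1 | intermediate
9 | 7-hydroxy-2,2-dimethyl-2H-chromene-6-carbaldehyde | CC1(C)C=Cc2cc(C=O)c(O)cc2O1 | intermediate
10 | 7-(methoxymethoxy)-2,2-dimethyl-2H-chromene-6-carbaldehyde | COCOc1cc2c(cc1C=O)C=CC(C)(C)O2 | intermediate
11 | enol diisopinocampheylborinate of 5 (O-boryl enol ether of the acetyl group, Ipc groups as in (+)-Ipc2BCl, not isolated) | C=C(OB([C@H]1C[C@H]2C[C@@H]([C@@H]1C)C2(C)C)[C@H]1C[C@H]2C[C@@H]([C@@H]1C)C2(C)C)c1c(OCOC)cc(OCOC)c(CC=C(C)C)c1OS(=O)(=O)C(F)(F)F | intermediate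
12 | boron aldolate, the O-diisopinocampheylboryl derivative of (S)-aldol 13 (not isolated) | CC(C)=CCc1c(OCOC)cc(OCOC)c(C(=O)C[C@H](OB([C@H]2C[C@H]3C[C@@H]([C@@H]2C)C3(C)C)[C@H]2C[C@H]3C[C@@H]([C@@H]2C)C3(C)C)c2cc3c(cc2OCOC)OC(C)(C)C=C3)c1OS(=O)(=O)C(F)(F)F | intermediate
13 | 2-{(3S)-3-hydroxy-3-[7-(methoxymethoxy)-2,2-dimethyl-2H-chromen-6-yl]propanoyl}-3,5-bis(methoxymethoxy)-6-(3-methylbut-2-enyl)phenyl trifluoromethanesulfonate | CC(C)=CCc1c(OCOC)cc(OCOC)c(C(=O)C[C@H](O)c2cc3c(cc2OCOC)OC(C)(C)C=C3)c1OS(=O)(=O)C(F)(F)F | intermediate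
14 | 2-{(1S,3S)-1,3-dihydroxy-3-[7-(methoxymethoxy)-2,2-dimethyl-2H-chromen-6-yl]propyl}-3,5-bis(methoxymethoxy)-6-(3-methylbut-2-enyl)phenyl trifluoromethanesulfonate (anti diol) | CC(C)=CCc1c(OCOC)cc(OCOC)c([C@@H](O)C[C@H](O)c2cc3c(cc2OCOC)OC(C)(C)C=C3)c1OS(=O)(=O)C(F)(F)F | intermediate
15 | (2S,4S)-5,7-bis(methoxymethoxy)-2-[7-(methoxymethoxy)-2,2-dimethyl-2H-chromen-6-yl]-8-(3-methylbut-2-enyl)chroman-4-ol (2,4-cis) | CC(C)=CCc1c(OCOC)cc(OCOC)c2c1O[C@H](c1cc3c(cc1OCOC)OC(C)(C)C=C3)C[C@@H]2O | intermediate
16 | (2S)-5,7-bis(methoxymethoxy)-2-[7-(methoxymethoxy)-2,2-dimethyl-2H-chromen-6-yl]-8-(3-methylbut-2-enyl)chroman-4-one | CC(C)=CCc1c(OCOC)cc(OCOC)c2c1O[C@H](c1cc3c(cc1OCOC)OC(C)(C)C=C3)CC2=O | intermediate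
17 | (2S)-5,7-dihydroxy-2-(7-hydroxy-2,2-dimethyl-2H-chromen-6-yl)-8-(3-methylbut-2-enyl)chroman-4-one (CNP0150213.1) | CC(C)=CCc1c(O)cc(O)c2c1O[C@H](c1cc3c(cc1O)OC(C)(C)C=C3)CC2=O | target

Total step count: 11. Longest linear sequence: 8 steps (steps 1–3 and 7–11; the branch through steps 4–6 and 7–11 is equally long).

Steps most likely to fail

1. Step 9.
- What may go wrong: oxidative addition at the doubly ortho-substituted C8a may be slow. That would let base-induced S–O cleavage of the sulfonate, sulfonyl transfer to the neighbouring C4 hydroxyl, or beta-hydride elimination with net reductive loss of the leaving group take over.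
- The fallback gives up the aryl–oxygen closure. It closes ring C at O1–C2 by conjugate addition and secures the stereocentre by kinetic resolution.
- It sets out from 4 and 10. A Claisen–Schmidt condensation (KOH, EtOH–H2O, rt) should give the 2′-hydroxychalcone (E)-1-[2-hydroxy-4,6-bis(methoxymethoxy)-3-(3-methylbut-2-enyl)phenyl]-3-[7-(methoxymethoxy)-2,2-dimethyl-2H-chromen-6-yl]prop-2-en-1-one F1.
- NaOAc in refluxing EtOH should cyclise F1 through its only free phenol (oxa-Michael addition) to rac-5,7-bis(methoxymethoxy)-2-[7-(methoxymethoxy)-2,2-dimethyl-2H-chromen-6-yl]-8-(3-methylbut-2-enyl)chroman-4-one F2.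
- A Noyori transfer hydrogenation run as a kinetic resolution (RuCl[(R,R)-TsDPEN](p-cymene), HCO2H–Et3N, EtOAc, rt) is a known way to enantiopure flavanones. It should reduce the 2R enantiomer to the separable (2R,4R)-5,7-bis(methoxymethoxy)-2-[7-(methoxymethoxy)-2,2-dimethyl-2H-chromen-6-yl]-8-(3-methylbut-2-enyl)chroman-4-ol F3 and leave the 2S ketone.
- The fallback comes back to the route at 16.

2. Step 7.
- What may go wrong: facial selectivity may be poor, because the hindered, twisted aryl ketone partner weakens the discrimination exerted by the isopinocampheyl ligands. Addition to the electron-rich aldehyde may also be sluggish.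
- The fallback sets the stereocentre by catalytic ketone reduction instead of aldol face control.
- It sets out from 5 and 10. An achiral boron aldol reaction (c-Hex2BCl, Et3N, Et2O; buffered H2O2 work-up) should give rac-2-{3-hydroxy-3-[7-(methoxymethoxy)-2,2-dimethyl-2H-chromen-6-yl]propanoyl}-3,5-bis(methoxymethoxy)-6-(3-methylbut-2-enyl)phenyl trifluoromethanesulfonate F4.
- Dess–Martin oxidation should convert F4 into the 1,3-diketone 2-{3-[7-(methoxymethoxy)-2,2-dimethyl-2H-chromen-6-yl]-3-oxopropanoyl}-3,5-bis(methoxymethoxy)-6-(3-methylbut-2-enyl)phenyl trifluoromethanesulfonate F5.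
- Noyori transfer hydrogenation (RuCl[(S,S)-TsDPEN](p-cymene), HCO2H–Et3N, rt) should reduce the accessible ring B carbonyl to the S carbinol. The doubly ortho-substituted ring A carbonyl is expected to remain.
- The fallback comes back to the route at 13.

3. Step 11.
- What may go wrong: protic acid may trigger cyclisation of the prenyl group onto the 7-OH, attack on the chromene double bond, or reversible opening of ring C at the strongly stabilised C2 benzylic position with erosion of enantiomeric purity.
- The fallback avoids Brønsted acid by exchanging the protecting groups and finishing with fluoride.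
- It sets out from 16. TESOTf and 2,2′-bipyridyl in MeCN (0 °C → rt) effect a known direct conversion of aryl MOM ethers into aryl silyl ethers. This should give (2S)-5,7-bis(triethylsilyloxy)-2-[7-(triethylsilyloxy)-2,2-dimethyl-2H-chromen-6-yl]-8-(3-methylbut-2-enyl)chroman-4-one F6.
- Et3N·3HF in THF at 0 °C should desilylate F6 under nearly neutral conditions.
- The fallback comes back to the route at 17.

Further compounds
F1 | step 9 | (E)-1-[2-hydroxy-4,6-bis(methoxymethoxy)-3-(3-methylbut-2-enyl)phenyl]-3-[7-(methoxymethoxy)-2,2-dimethyl-2H-chromen-6-yl]prop-2-en-1-one | CC(C)=CCc1c(OCOC)cc(OCOC)c(C(=O)/C=C/c2cc3c(cc2OCOC)OC(C)(C)C=C3)c1O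
F2 | step 9 | rac-5,7-bis(methoxymethoxy)-2-[7-(methoxymethoxy)-2,2-dimethyl-2H-chromen-6-yl]-8-(3-methylbut-2-enyl)chroman-4-one | CC(C)=CCc1c(OCOC)cc(OCOC)c2c1OC(c1cc3c(cc1OCOC)OC(C)(C)C=C3)CC2=O
F3 | step 9 | (2R,4R)-5,7-bis(methoxymethoxy)-2-[7-(methoxymethoxy)-2,2-dimethyl-2H-chromen-6-yl]-8-(3-methylbut-2-enyl)chroman-4-ol | CC(C)=CCc1c(OCOC)cc(OCOC)c2c1O[C@@H](c1cc3c(cc1OCOC)OC(C)(C)C=C3)C[C@H]2O
F4 | step 7 | rac-2-{3-hydroxy-3-[7-(methoxymethoxy)-2,2-dimethyl-2H-chromen-6-yl]propanoyl}-3,5-bis(methoxymethoxy)-6-(3-methylbut-2-enyl)phenyl trifluoromethanesulfonate | CC(C)=CCc1c(OCOC)cc(OCOC)c(C(=O)CC(O)c2cc3c(cc2OCOC)OC(C)(C)C=C3)c1OS(=O)(=O)C(F)(F)F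
F5 | step 7 | 2-{3-[7-(methoxymethoxy)-2,2-dimethyl-2H-chromen-6-yl]-3-oxopropanoyl}-3,5-bis(methoxymethoxy)-6-(3-methylbut-2-enyl)phenyl trifluoromethanesulfonate | CC(C)=CCc1c(OCOC)cc(OCOC)c(C(=O)CC(=O)c2cc3c(cc2OCOC)OC(C)(C)C=C3)c1OS(=O)(=O)C(F)(F)F
F6 | step 11 | (2S)-5,7-bis(triethylsilyloxy)-2-[7-(triethylsilyloxy)-2,2-dimethyl-2H-chromen-6-yl]-8-(3-methylbut-2-enyl)chroman-4-one | CC(C)=CCc1c(O[Si](CC)(CC)CC)cc(O[Si](CC)(CC)CC)c2c1O[C@H](c1cc3c(cc1O[Si](CC)(CC)CC)OC(C)(C)C=C3)CC2=O
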